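The constants used here are assumed; the flask was simulated.

I began with the easy step, target ⇌ isomer of the product C, which runs without any catalyst.

    substrate + free catalyst ⇌ target + free catalyst, rate k1*[substrate]*[free catalyst] forward; the back reaction follows from the equilibrium constant (K1 = 0.84, k1 = 8.9 L mol⁻¹ min⁻¹)
    target + free catalyst ⇌ isomer of the product A + free catalyst, rate k2*[free catalyst]*[target] forward; the back reaction follows from the equilibrium constant (K2 = 2.1, k2 = 130 L mol⁻¹ min⁻¹)
    isomer of the product A ⇌ isomer of the product B (K3 = 0.68, k3 = 0.29 min⁻¹)
    isomer of the product B ⇌ substrate (k4 = 0.098 min⁻¹)
    substrate + free catalyst ⇌ idle complex, settled at all times (K5 = 11 L mol⁻¹)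
    free catalyst → spent catalyst (k6 = 0.25 min⁻¹)
    target ⇌ isomer of the product C (K7 = 1.8, k7 = 0.11 min⁻¹)

| flask | substrate | free catalyst | time | remark |
|---|---|---|---|---|
| midnight | 0.10 M (in portions, 3) | 10 mM | 40 min | the portions of substrate follow each other after 0.60 min, the first at the start |
| autumn | 0.10 M (in portions, 3) | 10 mM | 40 min | the portions of substrate follow each other after 1.2 min, the first at the start |
| winter | 0.10 M (in portions, 3) | 10 mM | 40 min | the portions of substrate follow each other after 2.5 min, the first at the start |
| dawn | 0.10 M (in portions, 3) | 10 mM | 40 min | the portions of substrate follow each other after 5.0 min, the first at the start |

- "hardly changes" means that all values lie within two and a half points (for a concentration: within two and a half percent of the largest)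
- run time (midnight): 40 min

- amount of target at the end, in percent of the substrate charged for midnight, autumn, winter, dawn, in this order
- the course of these numbers from the first flask to the last (falls, then rises / rises all the way / rises, then falls / hardly changes / falls all the way)

1. I followed one molecule standing in the pair of target and isomer of the product C once the free catalyst was dead. Every way out of that pair needs catalyst, so the molecule could only shuttle inside it, and balance puts 1.8 parts of isomer of the product C against one part of target. Its chance of ending as target is therefore the pair share, 35.7%: one part out of the parts of the pair together.

2. The pair has time to settle, because its relaxation half-life of 4.05 min is shorter than the run of 40 min. Free catalyst has an unsheltered half-life of 2.77 min, also shorter than the run.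

3. The first extreme was a catalyst that outlasts every step. All the isomers then balance, and target ends at 13.3% of the charge.

4. The second extreme was a catalyst that lives just long enough to balance substrate, target and the isomers of the products A and B, while isomer of the product C receives nothing. Target then stands at 17.5%, and the pair share leaves 6.25%.

5. Substrate shelters the catalyst in the idle complex, which stretches the catalyst half-life to 5.82 min at most, at the full charge. I placed the real flask between the extremes and nearer the second, because even that stretched half-life is shorter than the forward half-life of 6.3 min for target going to isomer of the product C by step 7 alone. So I committed to about 6.25% for midnight, as a figure on the low side.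

6. In midnight the last portion came at 1.20 min, within one unsheltered catalyst half-life. In dawn it came at 10.0 min, after at least 1.72 of the stretched half-lives, so I counted only the earlier portions there and reckoned 4.16%. That is a fall of 2.1 percentage points, inside the stated margin, so the course I committed to was hardly changes.

The forecast gave 9.2%, 9%, 8.4% and 7.2% with the course falls all the way, higher than my numbers and different in shape, holding that “the pool should shrink gently”.

The simulation gave 7.68%, 7.36%, 6.61% and 5.18%, and the course hardly changes. In dawn the free catalyst had fallen to 0.0446% of its charge at 40.0 min. In midnight, the pair share applied to target and isomer of the product C together at 40.0 min gives 7.52%, and target stood at 7.53% at 400 min. In dawn, the same share applied to that flask's pair at 40.0 min gives 5.00%, and target stood at 5.01% at 400 min.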